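**Plan**

- Numbering used: ring A = C1–C5 and C10 (C3 carbinol, C4 gem-dimethyl); ring B = C5–C10 (C5=C6 double bond, C8 methyl, C9 quaternary with a methyl group and C11H2–O); the aryl part is isofraxidin.
- Retrosynthesis: first the C11–O aryl ether is cut (Mitsunobu reaction with isofraxidin), then ring B at C6–C7 and C9–C10, giving a ring A enal (C6 as aldehyde) and a four-carbon organolithium C7–C8–C9=C11 that carries C9 as an enol ether.
- Enabling feature: C6–C5–C10 is an allyl unit whose vinylic end C6 carries C7 and whose allylic end C10 carries the quaternary C9. C6 can therefore act first as a carbonyl electrophile and then, by loss of the same oxygen, as one end of an allyl cation that C9 captures at C10, which leaves the double bond at C5=C6.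
- Forward: ring A is bought with C3 in place and turned into the enal; the C7–C11 piece is made from methyl (S)-3-hydroxy-2-methylpropanoate; step 10 joins the two and closes ring B; reduction, etherification and desilylation finish the route.
- Stereochemistry: C3 comes from the purchased hydroxy ketone, C8 from the purchased hydroxy ester, and C9 and C10 are set by C8 through a chair transition state in the ring closure.

Key step: step 10

Remark: compounds 10 to 15 are carried as E/Z mixtures of the enol ether, and 15 also as both C6 epimers, because both elements of isomerism disappear in cation 16; compounds 1 and 20 are taken as purchased.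

**Route**

Step 1
Reactants: 1 (S)-3-hydroxy-2,2-dimethylcyclohexan-1-one
Product: 2 (S)-3-((tert-butyldimethylsilyl)oxy)-2,2-dimethylcyclohexan-1-one
Conditions: TBSOTf, 2,6-lutidine, CH2Cl2, 0 °C
Reagents that add atoms: tert-butyldimethylsilyl trifluoromethanesulfonate, CC(C)(C)[Si](C)(C)OS(=O)(=O)C(F)(F)F
Why: O-silylation with a silyl triflate and a hindered pyridine base should protect the neopentyl-type secondary alcohol without touching the C3 stereocentre, and the silyl ether should survive base, organolithium and cold Lewis acid later.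

Step 2
Reactants: 2 (S)-3-((tert-butyldimethylsilyl)oxy)-2,2-dimethylcyclohexan-1-one
Product: 4 (S)-5-((tert-butyldimethylsilyl)oxy)-6,6-dimethylcyclohex-1-en-1-yl trifluoromethanesulfonate, via potassium enolate 3 (not isolated)
Conditions: KN(SiMe3)2, THF, −78 °C; then PhNTf2, −78 → 0 °C
Reagents that add atoms: N-phenylbis(trifluoromethanesulfonimide), O=S(=O)(N(c1ccccc1)S(=O)(=O)C(F)(F)F)C(F)(F)F
Why: The ketone has α-hydrogens only at C10, so enolisation is regiospecific and O-triflation (enol triflate synthesis) should fix the C5=C10 double bond; β-elimination of the silyloxy group cannot occur because C4 is quaternary.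

Step 3
Reactants: 4 (S)-5-((tert-butyldimethylsilyl)oxy)-6,6-dimethylcyclohex-1-en-1-yl trifluoromethanesulfonate
Product: 5 (S)-5-((tert-butyldimethylsilyl)oxy)-6,6-dimethylcyclohex-1-ene-1-carbaldehyde
Conditions: Pd(PPh3)4 (5 mol %), LiCl, CO (1 atm), Bu3SnH (slow addition), THF, 50 °C
Reagents that add atoms: carbon monoxide, [C-]#[O+]
Why: Palladium-catalysed reductive carbonylation of an enol triflate (CO insertion, then hydride transfer from Bu3SnH) should install C6 as the aldehyde while the double bond stays where the triflate put it.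

Step 4
Reactants: 6 methyl (S)-3-hydroxy-2-methylpropanoate
Product: 7 methyl (S)-3-((tert-butyldimethylsilyl)oxy)-2-methylpropanoate
Conditions: TBSCl, imidazole, CH2Cl2, 20 °C
Reagents that add atoms: tert-butyldimethylsilyl chloride, CC(C)(C)[Si](C)(C)Cl
Why: Routine silylation of a primary alcohol masks the future C7 oxygen through the carbonyl chemistry that follows; the stereocentre (the future C8) is not involved.

Step 5
Reactants: 7 methyl (S)-3-((tert-butyldimethylsilyl)oxy)-2-methylpropanoate
Product: 8 (S)-3-((tert-butyldimethylsilyl)oxy)-N-methoxy-N,2-dimethylpropanamide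
Conditions: MeNH(OMe)·HCl, i-PrMgCl, THF, −20 → 0 °C
Reagents that add atoms: N,O-dimethylhydroxylamine hydrochloride, CNOC.Cl
Why: Aminolysis of the ester by the magnesium amide of N,O-dimethylhydroxylamine is a standard conversion that does not enolise the α-stereocentre at this temperature.

Step 6
Reactants: 8 (S)-3-((tert-butyldimethylsilyl)oxy)-N-methoxy-N,2-dimethylpropanamide
Product: 9 (S)-4-((tert-butyldimethylsilyl)oxy)-3-methylbutan-2-one
Conditions: MeMgBr, THF, 0 °C
Reagents that add atoms: methylmagnesium bromide, C[Mg]Br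
Why: Grignard addition to an N-methoxy-N-methylamide is the standard ketone synthesis that stops after one addition; it brings in the C9 methyl group and C9 itself at the ketone level.

Step 7
Reactants: 9 (S)-4-((tert-butyldimethylsilyl)oxy)-3-methylbutan-2-one
Product: 10 (R)-tert-butyl((4-methoxy-2,3-dimethylbut-3-en-1-yl)oxy)dimethylsilane
Conditions: Ph3P(CH2OMe)Cl, KN(SiMe3)2, THF, 0 °C; then 9, −78 → 20 °C
Reagents that add atoms: (methoxymethyl)triphenylphosphonium chloride, COC[P+](c1ccccc1)(c1ccccc1)c1ccccc1.[Cl-]
Why: Wittig reaction of the methyl ketone with the methoxymethylene ylide should add C11 and make C9 a nucleophilic enol-ether carbon; the E/Z mixture is of no consequence and cold addition limits epimerisation next to the ketone.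

Step 8
Reactants: 10 (R)-tert-butyl((4-methoxy-2,3-dimethylbut-3-en-1-yl)oxy)dimethylsilane
Product: 11 (R)-4-methoxy-2,3-dimethylbut-3-en-1-ol
Conditions: Bu4NF, THF, 0 → 20 °C
Reagents that add atoms: none
Why: Fluoride cleaves the primary silyl ether under non-acidic conditions, which the acid-labile enol ether tolerates.

Step 9
Reactants: 11 (R)-4-methoxy-2,3-dimethylbut-3-en-1-ol
Product: 13 (R)-4-iodo-1-methoxy-2,3-dimethylbut-1-ene, via mesylate 12 (not isolated)
Conditions: MsCl, Et3N, THF, 0 °C; then NaI, 50 °C
Reagents that add atoms: sodium iodide, [Na+].[I-]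
Why: Mesylation followed by Finkelstein displacement (SN2 at the primary carbon C7) gives the iodide without free iodine or acid, neither of which the enol ether would survive.

Step 10
Reactants: 13 (R)-4-iodo-1-methoxy-2,3-dimethylbut-1-ene; 5 (S)-5-((tert-butyldimethylsilyl)oxy)-6,6-dimethylcyclohex-1-ene-1-carbaldehyde
Product: 18 (1R,2S,6S,8aR)-6-((tert-butyldimethylsilyl)oxy)-1,2,5,5-tetramethyl-1,2,3,5,6,7,8,8a-octahydronaphthalene-1-carbaldehyde, via organolithium 14 (not isolated), via lithium alkoxide 15 (not isolated), via allyl cation 16 (not isolated), via oxocarbenium ion 17 (not isolated)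
Conditions: t-BuLi (2 equiv), Et2O–pentane, −78 °C; then 5, −78 °C; then CH2Cl2, SnCl4, −78 → −40 °C; aq. NaHCO3
Reagents that add atoms: water (work-up), O
Why: Iodine–lithium exchange gives organolithium 14, which should add 1,2 to the carbonyl group of enal 5 (organolithium carbonyl addition, routine for hindered cyclohexenecarbaldehydes) and so form C6–C7 as lithium alkoxide 15; SnCl4 should then ionise the C6–O bond to allyl cation 16 (C6–C5–C10), whose capture by the tethered enol ether is the known Lewis-acid cation–olefin cyclisation with an enol-ether terminator (an intramolecular SN1′ Mukaiyama-type alkylation). Ring B closes by bond formation between C9 and the cation terminus C10, 6-endo with respect to the allyl unit and exo with respect to the enol ether, the alternative attack at C6 being a four-membered closure, and oxocarbenium ion 17 is hydrolysed to 18 on work-up. C10 is set by the C8 centre through a chair transition state in which the C8 methyl group and the ring A bond C10–C1 are both equatorial, and C9 by the same chair with C8–H eclipsing the enol double bond (minimal A(1,3) strain), which puts C11 equatorial and the C9 methyl group axial, that is 8S,9R,10R. C6 is planar in 16 and the enol-ether geometry does not enter the new centre, so both C6 epimers of 15 and both olefin isomers should converge on one product. The step needs attack at C10 and not C6 and a C5=C6 and not a C5=C10 double bond, both secured because the leaving oxygen sits on C6 and only the six-membered closure is open, and it needs the cation with C7 turned towards C10, secured by the C4 gem-dimethyl group that leaves room only for C6–H on its side. The C3 silyloxy group can stay equatorial while the new bond forms axially at C10, which corresponds to the 3,10-cis relation of the target, and the silyl ether should survive the aprotic Lewis acid at low temperature.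

Step 11
Reactants: 18 (1R,2S,6S,8aR)-6-((tert-butyldimethylsilyl)oxy)-1,2,5,5-tetramethyl-1,2,3,5,6,7,8,8a-octahydronaphthalene-1-carbaldehyde
Product: 19 ((1R,2S,6S,8aR)-6-((tert-butyldimethylsilyl)oxy)-1,2,5,5-tetramethyl-1,2,3,5,6,7,8,8a-octahydronaphthalen-1-yl)methanol
Conditions: NaBH4, MeOH, 0 °C
Reagents that add atoms: none
Why: Borohydride reduction of the aldehyde on the quaternary carbon gives the C11 alcohol; no stereocentre is formed, C9 cannot epimerise and the trisubstituted alkene is inert.

Step 12
Reactants: 19 ((1R,2S,6S,8aR)-6-((tert-butyldimethylsilyl)oxy)-1,2,5,5-tetramethyl-1,2,3,5,6,7,8,8a-octahydronaphthalen-1-yl)methanol; 20 7-hydroxy-6,8-dimethoxy-2H-chromen-2-one (isofraxidin)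
Product: 21 7-(((1R,2S,6S,8aR)-6-((tert-butyldimethylsilyl)oxy)-1,2,5,5-tetramethyl-1,2,3,5,6,7,8,8a-octahydronaphthalen-1-yl)methoxy)-6,8-dimethoxy-2H-chromen-2-one
Conditions: PPh3, DIAD, toluene (3 M), ultrasound, 40 °C
Reagents that add atoms: none
Why: Mitsunobu etherification should join the acidic phenol to the activated primary C11 oxygen by SN2 at a carbon that is not a stereocentre; high concentration with sonication is the known remedy for a hindered phenol paired with a neopentyl alcohol, and the silyl ether keeps C3–OH out of the reaction.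

Step 13
Reactants: 21 7-(((1R,2S,6S,8aR)-6-((tert-butyldimethylsilyl)oxy)-1,2,5,5-tetramethyl-1,2,3,5,6,7,8,8a-octahydronaphthalen-1-yl)methoxy)-6,8-dimethoxy-2H-chromen-2-one
Product: 22 7-(((1R,2S,6S,8aR)-6-hydroxy-1,2,5,5-tetramethyl-1,2,3,5,6,7,8,8a-octahydronaphthalen-1-yl)methoxy)-6,8-dimethoxy-2H-chromen-2-one
Conditions: HF·pyridine, THF, 0 → 20 °C
Reagents that add atoms: none
Why: Fluoride-mediated Si–O cleavage under mildly acidic conditions should free the C3 alcohol while sparing the coumarin lactone, the aryl ether and the alkene.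

**Compound list**

1 | (S)-3-hydroxy-2,2-dimethylcyclohexan-1-one | O=C1CCC[C@H](O)C1(C)C | starting material
2 | (S)-3-((tert-butyldimethylsilyl)oxy)-2,2-dimethylcyclohexan-1-one | O=C1CCC[C@H](O[Si](C)(C)C(C)(C)C)C1(C)C | intermediate
3 | potassium (S)-5-((tert-butyldimethylsilyl)oxy)-6,6-dimethylcyclohex-1-en-1-olate | [K+].[O-]C1=CCC[C@H](O[Si](C)(C)C(C)(C)C)C1(C)C | intermediate
4 | (S)-5-((tert-butyldimethylsilyl)oxy)-6,6-dimethylcyclohex-1-en-1-yl trifluoromethanesulfonate | O=S(=O)(OC1=CCC[C@H](O[Si](C)(C)C(C)(C)C)C1(C)C)C(F)(F)F | intermediate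
5 | (S)-5-((tert-butyldimethylsilyl)oxy)-6,6-dimethylcyclohex-1-ene-1-carbaldehyde | O=CC1=CCC[C@H](O[Si](C)(C)C(C)(C)C)C1(C)C | intermediate
6 | methyl (S)-3-hydroxy-2-methylpropanoate | COC(=O)[C@@H](C)CO | starting material
7 | methyl (S)-3-((tert-butyldimethylsilyl)oxy)-2-methylpropanoate | COC(=O)[C@@H](C)CO[Si](C)(C)C(C)(C)C | intermediate
8 | (S)-3-((tert-butyldimethylsilyl)oxy)-N-methoxy-N,2-dimethylpropanamide | CON(C)C(=O)[C@@H](C)CO[Si](C)(C)C(C)(C)C | intermediate
9 | (S)-4-((tert-butyldimethylsilyl)oxy)-3-methylbutan-2-one | CC(=O)[C@@H](C)CO[Si](C)(C)C(C)(C)C | intermediate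
10 | (R)-tert-butyl((4-methoxy-2,3-dimethylbut-3-en-1-yl)oxy)dimethylsilane (E/Z mixture) | COC=C(C)[C@@H](C)CO[Si](C)(C)C(C)(C)C | intermediate
11 | (R)-4-methoxy-2,3-dimethylbut-3-en-1-ol (E/Z mixture) | COC=C(C)[C@@H](C)CO | intermediate
12 | (R)-4-methoxy-2,3-dimethylbut-3-en-1-yl methanesulfonate (E/Z mixture) | COC=C(C)[C@@H](C)COS(C)(=O)=O | intermediate
13 | (R)-4-iodo-1-methoxy-2,3-dimethylbut-1-ene (E/Z mixture) | COC=C(C)[C@@H](C)CI | intermediate
14 | ((S)-4-methoxy-2,3-dimethylbut-3-en-1-yl)lithium (E/Z mixture) | COC=C(C)[C@@H](C)C[Li] | intermediate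
15 | lithium (3S)-1-((S)-5-((tert-butyldimethylsilyl)oxy)-6,6-dimethylcyclohex-1-en-1-yl)-5-methoxy-3,4-dimethylpent-4-en-1-olate (both C1 epimers, E/Z mixture) | [Li+].[O-]C(C[C@H](C)C(C)=COC)C1=CCC[C@H](O[Si](C)(C)C(C)(C)C)C1(C)C | intermediate
16 | (3S)-1-((S)-5-((tert-butyldimethylsilyl)oxy)-6,6-dimethylcyclohex-1-en-1-yl)-5-methoxy-3,4-dimethylpent-4-en-1-ylium (allyl cation over C6–C5–C10) | [CH+](C[C@H](C)C(C)=COC)C1=CCC[C@H](O[Si](C)(C)C(C)(C)C)C1(C)C | intermediate
17 | O-methyl oxocarbenium ion of aldehyde 18 | C[O+]=C[C@@]1(C)[C@@H]2CC[C@H](O[Si](C)(C)C(C)(C)C)C(C)(C)C2=CC[C@@H]1C | intermediate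
18 | (1R,2S,6S,8aR)-6-((tert-butyldimethylsilyl)oxy)-1,2,5,5-tetramethyl-1,2,3,5,6,7,8,8a-octahydronaphthalene-1-carbaldehyde | O=C[C@@]1(C)[C@@H]2CC[C@H](O[Si](C)(C)C(C)(C)C)C(C)(C)C2=CC[C@@H]1C | intermediate
19 | ((1R,2S,6S,8aR)-6-((tert-butyldimethylsilyl)oxy)-1,2,5,5-tetramethyl-1,2,3,5,6,7,8,8a-octahydronaphthalen-1-yl)methanol | OC[C@@]1(C)[C@@H]2CC[C@H](O[Si](C)(C)C(C)(C)C)C(C)(C)C2=CC[C@@H]1C | intermediate
20 | 7-hydroxy-6,8-dimethoxy-2H-chromen-2-one (isofraxidin) | COc1cc2ccc(=O)oc2c(OC)c1O | starting material
21 | 7-(((1R,2S,6S,8aR)-6-((tert-butyldimethylsilyl)oxy)-1,2,5,5-tetramethyl-1,2,3,5,6,7,8,8a-octahydronaphthalen-1-yl)methoxy)-6,8-dimethoxy-2H-chromen-2-one | COc1cc2ccc(=O)oc2c(OC)c1OC[C@@]1(C)[C@@H]2CC[C@H](O[Si](C)(C)C(C)(C)C)C(C)(C)C2=CC[C@@H]1C | intermediate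
22 | 7-(((1R,2S,6S,8aR)-6-hydroxy-1,2,5,5-tetramethyl-1,2,3,5,6,7,8,8a-octahydronaphthalen-1-yl)methoxy)-6,8-dimethoxy-2H-chromen-2-one | COc1cc2ccc(=O)oc2c(OC)c1OC[C@@]1(C)[C@@H]2CC[C@H](O)C(C)(C)C2=CC[C@@H]1C | target

**Step count and risks**

Total steps: 13. Longest linear sequence: 10 steps (steps 4 to 13, from compound 6).

Steps most likely to fail:

1. Step 10. The allyl cation may lose a proton to a conjugated diene before it is captured. Ring closure may pass through a boat or a chair with the C8 methyl group axial, which erodes control at C9 and C10. The Lewis acid may cleave the silyl ether or drive a further Prins-type reaction between the new aldehyde and the C5=C6 double bond.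

2. Step 12. SN2 displacement at the neopentyl carbon C11 by a phenol flanked by two methoxy groups may be too slow, so that the activated alcohol is consumed by alkylation of the reduced azodicarboxylate. Fallback: setting out from 20, triflation (Tf2O, pyridine, CH2Cl2, 0 °C) would give 6,8-dimethoxy-2-oxo-2H-chromen-7-yl trifluoromethanesulfonate F1. Palladium-catalysed C–O cross-coupling of F1 with alcohol 19 (Pd2(dba)3, 2-(di-tert-butylphosphino)-3-methoxy-6-methyl-2′,4′,6′-triisopropylbiphenyl, Cs2CO3, toluene, 90 °C) would give 21 and rejoin the route there. The ether bond is then made at the aryl carbon, so no substitution at the neopentyl carbon is needed.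

3. Step 3. Hydride transfer to palladium may outrun CO insertion at the hindered alkenyl position next to the quaternary C4, giving simple reduction of the triflate, and oxidative addition may be slow. Fallback: setting out from 2, condensation with 2,4,6-triisopropylbenzenesulfonyl hydrazide (cat. HCl, THF, 20 °C) would give (S)-N'-(3-((tert-butyldimethylsilyl)oxy)-2,2-dimethylcyclohexylidene)-2,4,6-triisopropylbenzenesulfonohydrazide F2. A Shapiro reaction (n-BuLi, 2.2 equiv, TMEDA–hexane, −78 → 0 °C) would give ((S)-5-((tert-butyldimethylsilyl)oxy)-6,6-dimethylcyclohex-1-en-1-yl)lithium F3, which is formylated with DMF at −78 °C to give 5, where the route is rejoined.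

Further compounds
F1 | step 12 | 6,8-dimethoxy-2-oxo-2H-chromen-7-yl trifluoromethanesulfonate | COc1cc2ccc(=O)oc2c(OC)c1OS(=O)(=O)C(F)(F)F
F2 | step 3 | (S)-N'-(3-((tert-butyldimethylsilyl)oxy)-2,2-dimethylcyclohexylidene)-2,4,6-triisopropylbenzenesulfonohydrazide | CC(C)c1cc(C(C)C)c(S(=O)(=O)NN=C2CCC[C@H](O[Si](C)(C)C(C)(C)C)C2(C)C)c(C(C)C)c1
F3 | step 3 | ((S)-5-((tert-butyldimethylsilyl)oxy)-6,6-dimethylcyclohex-1-en-1-yl)lithium | [Li]C1=CCC[C@H](O[Si](C)(C)C(C)(C)C)C1(C)C
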